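Rings B and C (C8–C15 with both methyl groups) are disconnected at C9–C10 and C3–C8. This turns the hydrindane into a 1,3,8-nonatriene whose ten carbons, C15 carbinol stereocentre and C8=C9 vinyl group are all present in (S)-linalool. A single thermal intramolecular Diels–Alder reaction of the dienylidene malonate C3=C12–C11=C10 with that vinyl group closes both rings, sets C9 and C10 and leaves the malonate carbon as the future spiro centre C3 beside a C11=C12 alkene. The precursor is the triethylsilyl ether of the linalool-derived (E)-enal condensed with dimethyl malonate. Lactonisation onto C11 and a diketone-dianion annulation then complete rings B and A.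

Key step: step 4

Remarks on the chemistry (assumptions):
- Atom labels follow the target: ring A = C1 (gem-diprenyl), C2 (C=O), C3 (spiro), C4 (C=O), C5 (isobutyryl-bearing), C6 (enol); ring B = C3, C8, C9, C10, C11 (carbinol), C12; ring C = C9, C10, C13, C14, C15 (carbinol).
- (S)-(+)-Linalool of high enantiomeric purity is assumed to be purchasable.
- The stereodescriptors of all planned intermediates were checked against the target and are consistent: C15 from linalool, trans C9/C10 fusion, C15 oxygen cis to C8, C11 oxygen and C2 on the face of H9.
- The tertiary alcohol is carried as its triethylsilyl ether: a trimethylsilyl ether would not be expected to survive SeO2/t-BuOOH, amine/acid condensation and chromatography, while the steric demand at oxygen stays below that of the C15 methyl group.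
- The enolised β-triketone of ring A is tautomerically mobile; one tautomer is drawn throughout.

Step 1
Reactants: 1 (S)-linalool
Product: 2 triethyl{[(3S)-3,7-dimethylocta-1,6-dien-3-yl]oxy}silane
Conditions: TESOTf, 2,6-lutidine, CH2Cl2, −78 to 0 °C
Reagents that add atoms: triethylsilyl trifluoromethanesulfonate, CC[Si](CC)(CC)OS(=O)(=O)C(F)(F)F
Why: Silyl ether formation of a tertiary alcohol with a silyl triflate and a hindered pyridine base; the C15 stereocentre is not touched, and the triethylsilyl group should survive allylic oxidation, amine-catalysed condensation and heating yet leave with dilute acid.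

Step 2
Reactants: 2 triethyl{[(3S)-3,7-dimethylocta-1,6-dien-3-yl]oxy}silane
Product: 4 (2E,6S)-2,6-dimethyl-6-(triethylsilyloxy)octa-2,7-dienal, via allylic alcohol 3 (not isolated)
Conditions: SeO2 (0.3 equiv), t-BuOOH, CH2Cl2, 0 °C to rt; then MnO2, CH2Cl2, rt
Reagents that add atoms: tert-butyl hydroperoxide, CC(C)(C)OO (oxygen delivered through catalytic selenium dioxide, O=[Se]=O)
Why: SeO2 allylic oxidation (ene reaction, then 2,3-sigmatropic shift) should hydroxylate only the (E)-methyl group of the trisubstituted alkene, since the vinyl group has no allylic hydrogen, and MnO2 oxidation of the allylic alcohol should then converge the mixture on the (E)-enal.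

Step 3
Reactants: 4 (2E,6S)-2,6-dimethyl-6-(triethylsilyloxy)octa-2,7-dienal; 5 dimethyl malonate
Product: 6 dimethyl 2-[(2E,6S)-2,6-dimethyl-6-(triethylsilyloxy)octa-2,7-dien-1-ylidene]malonate
Conditions: piperidine (0.2 equiv), AcOH (0.2 equiv), 4 Å MS, PhMe, 60 °C
Reagents that add atoms: dimethyl malonate (5), COC(=O)CC(=O)OC
Why: Knoevenagel condensation through the piperidinium iminium ion; the α-methyl group of the enal slows conjugate addition so that 1,2-condensation should prevail, the (E)-C10=C11 geometry is kept, and the new C3=C12 bond carries two identical esters.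

Step 4
Reactants: 6 dimethyl 2-[(2E,6S)-2,6-dimethyl-6-(triethylsilyloxy)octa-2,7-dien-1-ylidene]malonate
Product: 7 dimethyl (1S,3aS,7aR)-1,4-dimethyl-1-(triethylsilyloxy)-1,2,3,3a,7,7a-hexahydro-6H-indene-6,6-dicarboxylate
Conditions: PhMe (0.01 M), BHT (cat.), 185 °C, sealed tube
Reagents that add atoms: none
Why: Intramolecular Diels–Alder reaction: a concerted, asynchronous (4+2) cycloaddition in which the electron-poor diene C3=C12–C11=C10, its LUMO lowered by the two esters, adds suprafacially to the unactivated C8=C9 vinyl group and forms C9–C10 and C3–C8. The closest known reaction type is the thermal cyclisation of (E)-1,3,8-nonatrienes to hexahydroindenes. Ring C (C9, C10, C13, C14, C15) closes as the tether ring through the C9–C10 bond and ring B (C3, C8, C9, C10, C11, C12) as the new cyclohexene; the three-carbon tether allows only the fused and not the bridged orientation. C9 is set by the C15 stereocentre, because in the nascent cyclopentane the C15 methyl group should take the pseudo-equatorial site and the smaller silyloxy oxygen the pseudo-axial one, which selects the vinyl face that places C8 cis to oxygen; C10 is then set relative to C9 by the anti (trans-fusing) arrangement of the (E)-C10=C11 diene. The step needs anti over syn and one vinyl face over the other: the C11 methyl group, cis to the tether on C10=C11, should clash with C13/C14 when the tether folds under the diene (syn), and the fully substituted C15 leaves only arrangements that differ in which of its two substituents is pseudo-axial. No other pericyclic path is open, since C15 has no hydrogen for an ene reaction and the (E)-diene has no cis-alkyl hydrogen for a 1,5-shift.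

Step 5
Reactants: 7 dimethyl (1S,3aS,7aR)-1,4-dimethyl-1-(triethylsilyloxy)-1,2,3,3a,7,7a-hexahydro-6H-indene-6,6-dicarboxylate
Product: 8 (1S,3aS,7aR)-1-hydroxy-1,4-dimethyl-1,2,3,3a,7,7a-hexahydro-6H-indene-6,6-dicarboxylic acid
Conditions: KOH, MeOH/H2O (3:1), 70 °C; then 2 M HCl (pH 1), THF, rt
Reagents that add atoms: potassium hydroxide/water (hydroxide oxygen enters both carboxyl groups), [K+].[OH-] and O
Why: Saponification of a malonic diester (C3 has no hydrogen, so neither epimerisation nor alkene migration is possible), followed in the same flask by acid hydrolysis of the tertiary silyl ether; the diacid is kept at room temperature so that it should not decarboxylate.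

Step 6
Reactants: 8 (1S,3aS,7aR)-1-hydroxy-1,4-dimethyl-1,2,3,3a,7,7a-hexahydro-6H-indene-6,6-dicarboxylic acid
Product: 10 iodolactone methyl ester, via iodolactone acid 9 (not isolated)
Conditions: I2, KHCO3, DMF, 0 °C to rt, dark; then MeI, rt
Reagents that add atoms: iodine, II; iodomethane, CI
Why: Iodolactonisation: in the trans-fused half-chair only the pseudo-axial carboxylate on the H9 face can reach C11 and open the iodonium ion at the tertiary carbon in a trans-diaxial sense, which sets C11 (oxygen axial, syn to H9, anti to H10) and makes C3 a stereocentre (lactone carbonyl axial, free carboxyl equatorial); the remaining carboxylate is then O-methylated by MeI in the same flask.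

Step 7
Reactants: 10 iodolactone methyl ester
Product: 11 lactone methyl ester (C12 now CH2)
Conditions: Bu3SnH, AIBN (cat.), PhH, 80 °C
Reagents that add atoms: none
Why: Radical chain dehalogenation; the secondary C12 radical should abstract hydrogen from the stannane faster than it rearranges, neither neighbour of C12 carries hydrogen so no elimination can compete, and the C12 stereocentre is erased as intended.

Step 8
Reactants: 11 lactone methyl ester; 12 5-methylhexane-2,4-dione
Product: 14 spiro triketone diol, via triketo ester 13 (not isolated)
Conditions: 12 (4 equiv), LiN(iPr)2 (8 equiv), THF, 0 °C; add 11, −78 to 0 °C; then MeOH, NaOMe, 50 °C; 1 M HCl to pH 4, 0 °C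
Reagents that add atoms: 5-methylhexane-2,4-dione (12), CC(=O)CC(=O)C(C)C
Why: Acylation of a β-diketone dianion at its terminal carbon by the strained bridged lactone, which should be the more electrophilic of the two non-enolisable acyl groups (ester held in the less stabilised E geometry, plus ring strain), gives the 3,5,7-triketo ester; its internal carbon C5 then closes ring A on the methyl ester by Claisen (Dieckmann-type) condensation, the aldol alternative being blocked by quaternary C3, and because the lactone carbonyl held cis to the C11 oxygen becomes C2 while the equatorial ester becomes C4, the spiro C3 configuration of the target follows.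

Step 9
Reactants: 14 spiro triketone diol; 15 prenyl bromide
Product: 16 target compound CNP0273836.6
Conditions: prenyl bromide (2.3 equiv), NaOMe (3.2 equiv), MeOH, 0 °C to rt
Reagents that add atoms: prenyl bromide (15), CC(C)=CCBr
Why: Double C-alkylation of the enolised cyclic β-triketone at C1, the only ring carbon still bearing hydrogen, under protic conditions that favour C- over O-alkylation (the gem-diprenylation known for acylphloroglucinols); C5 is fully substituted and the tertiary alcohols should not be alkylated.

Compound list
1 | (S)-linalool | C=C[C@@](C)(O)CCC=C(C)C | starting material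
2 | triethyl{[(3S)-3,7-dimethylocta-1,6-dien-3-yl]oxy}silane | C=C[C@@](C)(O[Si](CC)(CC)CC)CCC=C(C)C | intermediate
3 | (2E,6S)-2,6-dimethyl-6-(triethylsilyloxy)octa-2,7-dien-1-ol (allylic alcohol, formed in the flask) | C=C[C@@](C)(O[Si](CC)(CC)CC)CC/C=C(C)/CO | intermediate
4 | (2E,6S)-2,6-dimethyl-6-(triethylsilyloxy)octa-2,7-dienal | C=C[C@@](C)(O[Si](CC)(CC)CC)CC/C=C(C)/C=O | intermediate
5 | dimethyl malonate | COC(=O)CC(=O)OC | starting material
6 | dimethyl 2-[(2E,6S)-2,6-dimethyl-6-(triethylsilyloxy)octa-2,7-dien-1-ylidene]malonate (key-step precursor) | C=C[C@@](C)(O[Si](CC)(CC)CC)CC/C=C(C)/C=C(C(=O)OC)C(=O)OC | intermediate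
7 | dimethyl (1S,3aS,7aR)-1,4-dimethyl-1-(triethylsilyloxy)-1,2,3,3a,7,7a-hexahydro-6H-indene-6,6-dicarboxylate (trans-fused, C11=C12 alkene, silyloxy cis to C8; key-step product) | COC(=O)C1(C[C@@H]2[C@H](CC[C@]2(C)O[Si](CC)(CC)CC)C(C)=C1)C(=O)OC | intermediate
8 | (1S,3aS,7aR)-1-hydroxy-1,4-dimethyl-1,2,3,3a,7,7a-hexahydro-6H-indene-6,6-dicarboxylic acid | OC(=O)C1(C[C@@H]2[C@H](CC[C@]2(C)O)C(C)=C1)C(=O)O | intermediate
9 | iodolactone acid: γ-lactone from the C3 carboxyl on the H9 face to O–C11 (6-oxabicyclo[3.2.1]octan-7-one unit, bridgeheads C3 and C11), iodine on C12 anti to the lactone oxygen, second C3 carboxyl free, trans C9/C10 fusion, C15 tertiary alcohol cis to C8 (formed in the flask) | OC(=O)[C@]12C[C@@H]3[C@H](CC[C@]3(C)O)[C@](C)(OC1=O)[C@H]2I | intermediate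
10 | iodolactone methyl ester: as 9 with the equatorial C3 carboxyl as its methyl ester | COC(=O)[C@]12C[C@@H]3[C@H](CC[C@]3(C)O)[C@](C)(OC1=O)[C@H]2I | intermediate
11 | lactone methyl ester: as 10 with C12 as CH2 | COC(=O)[C@]12C[C@@H]3[C@H](CC[C@]3(C)O)[C@](C)(OC1=O)C2 | intermediate
12 | 5-methylhexane-2,4-dione | CC(=O)CC(=O)C(C)C | starting material
13 | triketo ester: C3 bears the axial 6-methyl-1,3,5-trioxoheptyl chain (C2, C1, C6, C5, isobutyryl) and the equatorial methyl ester; C11 and C15 tertiary alcohols free (formed in the flask) | COC(=O)[C@@]1(C(=O)CC(=O)CC(=O)C(C)C)C[C@@H]2[C@H](CC[C@]2(C)O)[C@](C)(O)C1 | intermediate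
14 | spiro triketone diol: ring A closed as 5-isobutyryl-6-hydroxycyclohex-5-ene-2,4-dione with C1 still CH2, spiro at C3 to the trans-hydrindane diol, C2 on the face of the C11 hydroxyl | CC(C)C(=O)C1=C(O)CC(=O)[C@@]2(C[C@@H]3[C@H](CC[C@]3(C)O)[C@](C)(O)C2)C1=O | intermediate
15 | prenyl bromide (1-bromo-3-methylbut-2-ene) | CC(C)=CCBr | starting material
16 | CNP0273836.6 (1,1-diprenyl spiro acylphloroglucinol–hydrindane diol) | CC(C)=CCC1(CC=C(C)C)C(=O)[C@@]2(C[C@@H]3[C@H](CC[C@]3(C)O)[C@](C)(O)C2)C(=O)C(C(=O)C(C)C)=C1O | target

Total step count: 9. Longest linear sequence: 9 steps, from (S)-linalool (1) to 16.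

Steps most likely to fail

Step 4. The cycloaddition needs a high temperature, at which discrimination between the anti and syn transition states and between the two vinyl faces may be incomplete, and slow polymerisation of the electron-poor diene may compete. The fallback sets out from enal 4 and comes back at diacid 8. Enal 4 is condensed with 2,2-dimethyl-1,3-dioxane-4,6-dione (piperidinium acetate, CH2Cl2, rt) to the dienylidene Meldrum's acid F1. This cyclic, planar and far more electron-poor diene should undergo the same cycloaddition at 80–110 °C in PhMe, where the competing transition states are better separated, giving the spiro Meldrum's acid adduct F2. Aqueous KOH/THF and then 2 M HCl open the dioxanedione and remove the silyl group to give 8.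

Step 8. The terminal carbanion may acylate at the methyl ester instead of the lactone, which would lead to the C3 epimer. Ring closure may also stop at the open triketone or proceed through oxygen. The fallback sets out from iodolactone acid 9 (isolated by leaving out MeI in step 6) and comes back at triketo ester 13. Bu3SnH/AIBN gives the iodine-free lactone acid F3. With at least 5 equiv of the dianion of 12 the carboxyl group is present as its inert lithium salt, so only the lactone can be acylated, giving the hydroxy triketo acid F4. TMSCHN2 (1 equiv, PhMe/MeOH, 0 °C) should esterify the carboxylic acid faster than it methylates the enols and gives 13, which is closed with NaOMe/MeOH to 14 as in step 8.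

Step 9. O-alkylation or arrest after one prenyl group may compete with double C-alkylation at C1, and the basic medium may open ring A by retro-Claisen cleavage assisted by the C11 alkoxide. The fallback sets out from 14 and comes back at 16. Tsuji–Trost double C-allylation with allyl methyl carbonate and Pd(PPh3)4 (zerovalent palladium, THF, rt, no added base; O-allyl isomers re-ionise and funnel to carbon) gives the gem-diallyl triketone F5. Olefin cross-metathesis with 2-methyl-2-butene (second-generation Grubbs catalyst, CH2Cl2, 40 °C) then converts both allyl groups into prenyl groups.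

Further compounds
F1 | step 4 | 5-[(2E,6S)-2,6-dimethyl-6-(triethylsilyloxy)octa-2,7-dien-1-ylidene]-2,2-dimethyl-1,3-dioxane-4,6-dione | C=C[C@@](C)(O[Si](CC)(CC)CC)CC/C=C(C)/C=C1C(=O)OC(C)(C)OC1=O
F2 | step 4 | spiro Meldrum's acid adduct (trans-fused hexahydroindene, C3 spiro to the 2,2-dimethyl-1,3-dioxane-4,6-dione) | CC1(C)OC(=O)C2(C[C@@H]3[C@H](CC[C@]3(C)O[Si](CC)(CC)CC)C(C)=C2)C(=O)O1
F3 | step 8 | lactone acid (9 with C12 as CH2) | OC(=O)[C@]12C[C@@H]3[C@H](CC[C@]3(C)O)[C@](C)(OC1=O)C2
F4 | step 8 | hydroxy triketo acid (13 with the C3 carboxyl free) | OC(=O)[C@@]1(C(=O)CC(=O)CC(=O)C(C)C)C[C@@H]2[C@H](CC[C@]2(C)O)[C@](C)(O)C1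
F5 | step 9 | gem-diallyl spiro triketone diol (16 with allyl in place of prenyl at C1) | C=CCC1(CC=C)C(=O)[C@@]2(C[C@@H]3[C@H](CC[C@]3(C)O)[C@](C)(O)C2)C(=O)C(C(=O)C(C)C)=C1O
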